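## Structural features

Target 20 is a symmetric diarylmethane: two identical inner benzene rings are joined through one methylene carbon (C7), and each inner ring carries a two-carbon arm ending in a 4-hydroxy-3-methoxyphenyl outer ring. With each inner ring numbered C1 (arm), C2 (bridge), C3 (OMe), C4, C5 (OH), C6, the bridge carbon is flanked on both rings by the arm and the methoxyl, so C7 sits between four ortho substituents, and the free inner hydroxyl lies para to it. There is no stereocentre, hence none next to another; the problems are regiochemical: two 1,2,3,5-tetrasubstituted rings, a crowded C2–C7–C2' junction, and three kinds of phenolic oxygen (outer OH, inner para OH, inner ortho OMe) to be told apart. The fragile parts are the electron-rich phenols and the doubly activated benzhydrylic position (sensitive to oxidants and strong acid) and, on the way, the poly-beta-carbonyl intermediates, which self-condense if left unmasked. The key step exploits the fact that along C1–C6–C5–C4–C3–C2–C7–C2'–C3'–C4'–C5'–C6'–C1' every second carbon (C1, C5, C3, C7, C3', C5', C1') is a carbonyl carbon of a linear heptaketone; the meta relationship of the C3 and C5 oxygens is its signature. Two aldol closures, C2 onto C1 and C2' onto C1', therefore create both inner rings with arm, oxygens and bridge carbonyl in place, and the central 1,3,5-triketone can be stored as the 4-pyranone of 13. The resulting C7 ketone then distinguishes ortho from para hydroxyls by hydrogen bonding, which settles the oxygen differentiation.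

## Logic of the disconnections

20 to 19. Cut the four benzyl O–CH2 bonds and exchange C7–H for C7–OH. A diaryl carbinol carbon activated by two para oxygens is as hydrogenolysable as an aryl benzyl ether, so one operation can finish the synthesis. The gain is that no free phenol exists before the last step. The demand is that the catalyst reach a carbinol carbon between four ortho substituents.

19 to 18. C7–OH goes back to C7=O. The ketone is what the polyketide fold delivers and what tells the phenols apart. The demand is a hydride small enough for a tetra-ortho-substituted carbonyl.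

18 to 17. Cut the two O–CH3 bonds at C3 and C3'. These oxygens are the hydrogen-bonded ones, so they can be alkylated last among the phenols, once nothing else is acidic. The demand is forcing but otherwise ordinary etherification conditions.

17 to 16. Cut the two O–benzyl bonds at C5 and C5'. The para hydroxyls are more acidic and unhindered, so they react first with a weak base, and benzyl matches the group already on the outer rings. The demand is site selectivity between two pairs of phenols on each of two rings.

16 to 13. Cut C1–C2 and C1'–C2' and reconnect O to C3 and C3' as the pyranone ether. This removes both inner rings and the tetra-ortho-substituted junction at once and leaves an unbranched, symmetric chain with all carbons and oxygens in place. The demand is that the ring be opened by hydroxide before any aldol occurs, and that the chain fold in one register (C2 to C1) at both ends.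

13 to 12. The C1 and C1' carbonyls are re-masked as dioxolanes. A compound with six ketone-level carbons beside a pyranone cannot be carried through carbon–carbon bond formation, whereas 12 has only one reactive carbonyl per arm. The demand is an unmasking mild enough not to trigger condensation onto the intact pyranone.

12 to 11. C5=O and C5'=O go back to secondary alcohols, so that the arm–core bond can be made at the aldehyde oxidation level.

11 to 9 and two molecules of 8. Cut C4–C5 and C4'–C5'. The methyl carbons of 9 become nucleophilic on lateral deprotonation and 8 supplies C5 as an aldehyde. Making this bond at the ketone oxidation level instead (acylation by an ester or by an enolate-protected beta-keto ester) would give a product more acidic than 9, which consumes base, and would open a second deprotonation site next to the new ketone; an aldolate has neither defect. The demand is two successive lithiations of the same core; the carbinol configuration is irrelevant.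

8 to 7. The aldehyde goes back to the methyl ester, a stable and distillation-free precursor.

7 to 6. The dioxolane C–O bonds are cut back to the ketone. Masking is done here, where the ketone is the only electrophilic site besides the ester.

6 to 2 and 3. Cut C1–C6, an acyl–methylene bond formed by decarboxylative acylation. The C1 carbon is the carboxyl carbon of 2, so the arm enters with the correct length.

2 to 1. Cut the outer O–benzyl bond. One protecting group is used throughout and removed in the final hydrogenolysis.

## Other disconnections considered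

Alternative 1: The cut is at the two C5–O bonds, made as the last bond-forming event. In the forward sense bis{2-methoxy-6-[2-(3-methoxy-4-triisopropylsilyloxyphenyl)ethyl]phenyl}methane A1 would undergo iridium-catalysed C–H borylation at C5 and C5', the C–B bonds would be oxidised in the same flask to give the bis(triisopropylsilyl) ether of the target A2, and desilylation would give 20.
- In its favour: on each inner ring of A1, C5–H is the only arene hydrogen with no ortho substituent, and every outer-ring hydrogen has one, so steric control points to the right carbons. The reaction type is well established, neutral and mild, and it comes two steps from the end.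
- Against it here: the step builds no carbon skeleton. A1, with the crowded bridge and both arms, must first be made by separate C–C chemistry, which is the hard part of the problem. The benzylic C7–H bonds and the outer-ring position beside the small methoxyl are possible competing sites.
- Comparison: on mechanistic reliability of the key step the alternative is the better of the two. On protecting-group count it is about equal. On structure it addresses two C–O bonds, where the chosen plan creates two rings, two C–C bonds and the whole oxygen pattern. Its step economy depends entirely on an unspecified route to A1 and is unlikely to be better.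

Alternative 2: The cut is at C1–Ca and C1'–Ca', between inner rings and arms. Commercial 2,2',4,4'-tetrahydroxybenzophenone A3 would be benzylated at the para and methylated at the ortho hydroxyls to give bis(4-benzyloxy-2-methoxyphenyl)methanone A4. Ruthenium-catalysed, ketone-directed ortho C–H activation and linear addition to two molecules of 1-benzyloxy-4-ethenyl-2-methoxybenzene A5 would give bis{4-benzyloxy-2-methoxy-6-[2-(4-benzyloxy-3-methoxyphenyl)ethyl]phenyl}methanone A6, which is the same compound as 18 and would be finished by steps 11 and 12.
- In its favour: about five steps from commercial material, so step economy is clearly better than in the chosen plan. The ketone serves as directing group and as the future bridge. Each ring of A4 has a single free ortho hydrogen, so over-alkylation within a ring is excluded. The reaction type is known for aryl ketones.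
- Against it here: an ortho methoxyl on an aryl ketone offers the same catalyst a competing C–O cleavage. An electron-rich vinylarene is a less dependable partner than a vinylsilane (branched addition, oligomerisation). The second alkylation must occur on a ketone already twisted by three ortho substituents, whereas chelation-assisted metalation needs the carbonyl near the plane of the ring being attacked.
- Comparison: the alternative is equal or better on step count, convergence, availability of materials and precedent, and it shares the endgame. It is weaker in that the most congested bonds are made on preformed rings under catalyst control; the chosen plan builds the congestion in during aromatisation but pays with a longer sequence and an unprecedented double folding.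

Alternative 3: The cut takes C1–Ca and C2–C7 of one inner ring in a single operation. 1-Fluoro-3-methoxy-5-(triisopropylsilyloxy)benzene A7 would be lithiated between fluorine and methoxyl and lose fluoride to give 3-methoxy-5-(triisopropylsilyloxy)benzyne A9. [2-(4-Benzyloxy-3-methoxyphenyl)ethyl]magnesium bromide A8 would add at C1, and the C2 arylmagnesium would add to 2-[2-(4-benzyloxy-3-methoxyphenyl)ethyl]-6-methoxy-4-(triisopropylsilyloxy)benzaldehyde A10 (itself from the same sequence with a formamide as electrophile). The product would be the symmetric carbinol A11; deoxygenation, desilylation and hydrogenolysis would give 20.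
- In its favour: it is convergent, each elementary event is of a known type, the methoxyl dictates where the nucleophile adds to A9, and the three kinds of oxygen are distinct from the start. At roughly seven to eight steps its step economy is better than that of the chosen plan.
- Against it here: the excess of A8 needed to capture A9 also adds to A10, and faster than the hindered arylmagnesium does. Lithiation on the other side of fluorine would give an isomeric aryne. The tetra-ortho-substituted carbinol is formed from two 2,6-disubstituted partners in the slowest step. Three protecting-group types require three closing steps.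
- Comparison: the alternative is equal or better on convergence, step count and precedent. It is weaker in relying on a one-pot stoichiometric organometallic sequence at the most hindered carbon, where the chosen plan needs no organometallic reagent at C7 and makes both halves at once through symmetry.

Key step: step 8

Remark: checked atom by atom, 13, 16 and 20 are mutually consistent (13 loses one molecule of water overall in step 8) and needed no correction. The changes are in the route to 13: the arms are attached by aldol addition and oxidation instead of acylation, and the precursor is stored as its bis-dioxolane 12.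

## Route

Step 1
Reactants: 1 3-(4-hydroxy-3-methoxyphenyl)propanoic acid
Product: 2 3-(4-benzyloxy-3-methoxyphenyl)propanoic acid
Conditions: BnBr (1.3 eq), NaOH (3 eq), EtOH/H2O, reflux; then HCl to pH 2
Reagents that add atoms: benzyl bromide, BrCc1ccccc1
Why: Williamson etherification of the phenoxide–carboxylate dianion; in aqueous ethanol the phenoxide is by far the better nucleophile, and any benzyl ester that forms is saponified by the excess hydroxide before acidification.

Step 2
Reactants: 2 3-(4-benzyloxy-3-methoxyphenyl)propanoic acid; 3 potassium methyl malonate (potassium 3-methoxy-3-oxopropanoate)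
Product: 6 methyl 5-(4-benzyloxy-3-methoxyphenyl)-3-oxopentanoate, via acyl imidazolide 4 (not isolated), via chelated acylmalonate 5 (not isolated)
Conditions: 1,1'-carbonyldiimidazole (1.1 eq), THF, rt; then 3 (1.5 eq), MgCl2 (1.5 eq), Et3N (2.5 eq), THF/MeCN, rt to 45 °C; 1 M HCl
Reagents that add atoms: none
Why: Masamune–Brooks homologation: the acyl imidazolide C-acylates the magnesium enolate of the malonate half ester, and the chelated acylmalonate loses CO2 on acidification to give the beta-keto ester; the ether groups are inert.

Step 3
Reactants: 6 methyl 5-(4-benzyloxy-3-methoxyphenyl)-3-oxopentanoate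
Product: 7 methyl 2-{2-[2-(4-benzyloxy-3-methoxyphenyl)ethyl]-1,3-dioxolan-2-yl}acetate
Conditions: HOCH2CH2OH (2 eq), p-TsOH·H2O (5 mol%), toluene, reflux, Dean–Stark
Reagents that add atoms: ethylene glycol, OCCO
Why: acid-catalysed ketalisation driven by azeotropic removal of water; the ketone is far more electrophilic than the ester, and an aryl benzyl ether tolerates catalytic sulfonic acid.

Step 4
Reactants: 7 methyl 2-{2-[2-(4-benzyloxy-3-methoxyphenyl)ethyl]-1,3-dioxolan-2-yl}acetate
Product: 8 2-{2-[2-(4-benzyloxy-3-methoxyphenyl)ethyl]-1,3-dioxolan-2-yl}acetaldehyde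
Conditions: i-Bu2AlH (1.1 eq), CH2Cl2, −78 °C; MeOH, then KNaC4H4O6 (aq.)
Reagents that add atoms: none
Why: partial ester reduction; at −78 °C the aluminium hemiacetal, held by chelation to a ketal oxygen, does not collapse before the quench, so the aldehyde is not reduced further.

Step 5
Reactants: 9 2,6-dimethyl-4H-pyran-4-one; 8 2-{2-[2-(4-benzyloxy-3-methoxyphenyl)ethyl]-1,3-dioxolan-2-yl}acetaldehyde (2.1 eq in two portions)
Product: 11 2,6-bis(3-{2-[2-(4-benzyloxy-3-methoxyphenyl)ethyl]-1,3-dioxolan-2-yl}-2-hydroxypropyl)-4H-pyran-4-one (mixture of diastereomers), via mono-aldolate 10 (not isolated)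
Conditions: LiN(SiMe3)2 (1.05 eq), THF, −78 °C; 8 (1.0 eq); then LiN(SiMe3)2 (1.15 eq), −78 °C; 8 (1.1 eq); sat. NH4Cl
Reagents that add atoms: none
Why: lateral lithiation of a 2-methyl-4-pyranone gives a vinylogous enolate that adds through its methyl carbon to aldehydes (vinylogous aldol addition); the aldolate offers the second equivalent of base no C–H more acidic than the remaining methyl group, so the second addition occurs at the other end. The two carbinol centres are not controlled and are erased in step 6.

Step 6
Reactants: 11 2,6-bis(3-{2-[2-(4-benzyloxy-3-methoxyphenyl)ethyl]-1,3-dioxolan-2-yl}-2-hydroxypropyl)-4H-pyran-4-one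
Product: 12 2,6-bis(3-{2-[2-(4-benzyloxy-3-methoxyphenyl)ethyl]-1,3-dioxolan-2-yl}-2-oxopropyl)-4H-pyran-4-one
Conditions: Dess–Martin periodinane (2.6 eq), CH2Cl2, 0 °C to rt; Na2S2O3/NaHCO3 (aq.) work-up
Reagents that add atoms: none
Why: Dess–Martin oxidation of both secondary alcohols under near-neutral conditions that leave dioxolanes, pyranone and benzyl ethers untouched; the beta-hydroxyalkyl pyranone is never exposed to base, which could dehydrate it.

Step 7
Reactants: 12 2,6-bis(3-{2-[2-(4-benzyloxy-3-methoxyphenyl)ethyl]-1,3-dioxolan-2-yl}-2-oxopropyl)-4H-pyran-4-one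
Product: 13 2,6-bis[6-(4-benzyloxy-3-methoxyphenyl)-2,4-dioxohexyl]-4H-pyran-4-one
Conditions: 1 M HCl/THF (1:4), 0 °C to rt; extracted and used without chromatography
Reagents that add atoms: water, O
Why: acid-catalysed hydrolysis of the dioxolanes; in cold dilute acid the pyranone is too weak a carbon nucleophile to attack the liberated ketones, and the product is taken on at once because a free poly-beta-carbonyl compound does not store well.

Step 8
Reactants: 13 2,6-bis[6-(4-benzyloxy-3-methoxyphenyl)-2,4-dioxohexyl]-4H-pyran-4-one
Product: 16 bis{2,4-dihydroxy-6-[2-(4-benzyloxy-3-methoxyphenyl)ethyl]phenyl}methanone, via open-chain heptaketone 14 (not isolated), via half-cyclised aryl tetraketone 15 (not isolated)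
Conditions: KOH (2 M aq., degassed)/1,4-dioxane (1:1), Ar, rt to 45 °C; then 1 M HCl to pH 3, 0 °C
Reagents that add atoms: potassium hydroxide, [K+].[OH-]
Why: Proposed new method: hydroxide adds to pyranone position 2 (the future ring carbon C3) and retro-oxa-Michael opening releases the symmetric heptaketone 14 as a polyenolate, the hydroxide oxygen becoming one of the two C3 oxygens; the closest known reaction type is the hydroxide opening of a pyranone-masked tetraketone followed by a single aldol aromatisation to an acylresorcinol, here required twice in one chain. Each inner ring closes by a 6-(enolexo)-exo-trig aldol of the C2 (then C2') enolate carbon, which lies between the C7 and C3 carbonyls, onto the terminal C1 (C1') ketone, giving first 15 and then 16. Loss of water from each aldol and enolisation of the C3 and C5 carbonyls produce the resorcinol rings, which makes both closures irreversible and draws the reversible pre-equilibria forward. No stereocentre is formed. The selectivity needed is C2-to-C1 over C6-to-C7 and over C4-to-C3': C7 is the cross-conjugated centre of a doubly enolised triketone and, after the first closure, part of a vinylogous carboxylate, so it should be the poorest electrophile of the chain, whereas C1 has only one acidic neighbour and is the most ketone-like carbonyl. Opening the ring with aqueous base before any acid or heat keeps the intact pyranone from attacking C1 through its own ring carbon, the path to a xanthone. Oxygen is excluded because the polyenolates and the product phenolates are easily oxidised.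

Step 9
Reactants: 16 bis{2,4-dihydroxy-6-[2-(4-benzyloxy-3-methoxyphenyl)ethyl]phenyl}methanone
Product: 17 bis{4-benzyloxy-2-hydroxy-6-[2-(4-benzyloxy-3-methoxyphenyl)ethyl]phenyl}methanone
Conditions: BnBr (2.1 eq), K2CO3 (2.2 eq), acetone, reflux
Reagents that add atoms: benzyl bromide, BrCc1ccccc1
Why: site-selective Williamson etherification; the para hydroxyls are more acidic and unhindered, whereas the ortho hydroxyls are hydrogen-bonded to the carbonyl and flanked by it, the usual pattern for 2,4-dihydroxyaryl ketones with a weak base.

Step 10
Reactants: 17 bis{4-benzyloxy-2-hydroxy-6-[2-(4-benzyloxy-3-methoxyphenyl)ethyl]phenyl}methanone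
Product: 18 bis{4-benzyloxy-2-methoxy-6-[2-(4-benzyloxy-3-methoxyphenyl)ethyl]phenyl}methanone
Conditions: MeI (6 eq), K2CO3 (4 eq), DMF, 50 °C
Reagents that add atoms: iodomethane, CI
Why: O-methylation of the remaining chelated phenols under more forcing Williamson conditions (dipolar aprotic solvent, excess of a small electrophile); no other acidic group is left.

Step 11
Reactants: 18 bis{4-benzyloxy-2-methoxy-6-[2-(4-benzyloxy-3-methoxyphenyl)ethyl]phenyl}methanone
Product: 19 bis{4-benzyloxy-2-methoxy-6-[2-(4-benzyloxy-3-methoxyphenyl)ethyl]phenyl}methanol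
Conditions: LiAlH4 (2 eq), THF, 0 °C to reflux; then H2O
Reagents that add atoms: none
Why: hydride reduction of the diaryl ketone to the carbinol; LiAlH4 is small enough to reach the tetra-ortho-substituted carbonyl and the flanking methoxyls can assist delivery. The carbinol carbon bears two identical aryl groups, so no stereocentre arises.

Step 12
Reactants: 19 bis{4-benzyloxy-2-methoxy-6-[2-(4-benzyloxy-3-methoxyphenyl)ethyl]phenyl}methanol
Product: 20 bis{4-hydroxy-2-methoxy-6-[2-(4-hydroxy-3-methoxyphenyl)ethyl]phenyl}methane (CNP0079383.0)
Conditions: H2 (1 atm), Pd/C (10%), AcOH (cat.), EtOAc/MeOH, rt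
Reagents that add atoms: none
Why: heterogeneous hydrogenolysis; the four aryl benzyl ethers and the doubly benzylic C–O bond, activated by two para oxygens and a trace of acid, are all cleaved, while arene rings and methyl ethers are untouched.

## Compound list

1 | 3-(4-hydroxy-3-methoxyphenyl)propanoic acid | COc1cc(CCC(=O)O)ccc1O | starting material
2 | 3-(4-benzyloxy-3-methoxyphenyl)propanoic acid | COc1cc(CCC(=O)O)ccc1OCc1ccccc1 | intermediate
3 | potassium methyl malonate (potassium 3-methoxy-3-oxopropanoate) | COC(=O)CC(=O)[O-].[K+] | starting material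
4 | 1-[3-(4-benzyloxy-3-methoxyphenyl)propanoyl]-1H-imidazole | COc1cc(CCC(=O)n2ccnc2)ccc1OCc1ccccc1 | intermediate (not isolated)
5 | 5-(4-benzyloxy-3-methoxyphenyl)-2-(methoxycarbonyl)-3-oxopentanoic acid (present as its magnesium chelate) | COC(=O)C(C(=O)O)C(=O)CCc1ccc(OCc2ccccc2)c(OC)c1 | intermediate (not isolated)
6 | methyl 5-(4-benzyloxy-3-methoxyphenyl)-3-oxopentanoate | COC(=O)CC(=O)CCc1ccc(OCc2ccccc2)c(OC)c1 | intermediate
7 | methyl 2-{2-[2-(4-benzyloxy-3-methoxyphenyl)ethyl]-1,3-dioxolan-2-yl}acetate | COC(=O)CC1(CCc2ccc(OCc3ccccc3)c(OC)c2)OCCO1 | intermediate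
8 | 2-{2-[2-(4-benzyloxy-3-methoxyphenyl)ethyl]-1,3-dioxolan-2-yl}acetaldehyde | O=CCC1(CCc2ccc(OCc3ccccc3)c(OC)c2)OCCO1 | intermediate
9 | 2,6-dimethyl-4H-pyran-4-one | Cc1cc(=O)cc(C)o1 | starting material
10 | 2-(3-{2-[2-(4-benzyloxy-3-methoxyphenyl)ethyl]-1,3-dioxolan-2-yl}-2-hydroxypropyl)-6-methyl-4H-pyran-4-one (racemic; present as its lithium alkoxide) | Cc1cc(=O)cc(CC(O)CC2(CCc3ccc(OCc4ccccc4)c(OC)c3)OCCO2)o1 | intermediate (not isolated)
11 | 2,6-bis(3-{2-[2-(4-benzyloxy-3-methoxyphenyl)ethyl]-1,3-dioxolan-2-yl}-2-hydroxypropyl)-4H-pyran-4-one (mixture of racemic and meso forms) | O=c1cc(CC(O)CC2(CCc3ccc(OCc4ccccc4)c(OC)c3)OCCO2)oc(CC(O)CC2(CCc3ccc(OCc4ccccc4)c(OC)c3)OCCO2)c1 | intermediate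
12 | 2,6-bis(3-{2-[2-(4-benzyloxy-3-methoxyphenyl)ethyl]-1,3-dioxolan-2-yl}-2-oxopropyl)-4H-pyran-4-one | O=c1cc(CC(=O)CC2(CCc3ccc(OCc4ccccc4)c(OC)c3)OCCO2)oc(CC(=O)CC2(CCc3ccc(OCc4ccccc4)c(OC)c3)OCCO2)c1 | intermediate
13 | 2,6-bis[6-(4-benzyloxy-3-methoxyphenyl)-2,4-dioxohexyl]-4H-pyran-4-one | O=c1cc(CC(=O)CC(=O)CCc2ccc(OCc3ccccc3)c(OC)c2)oc(CC(=O)CC(=O)CCc2ccc(OCc3ccccc3)c(OC)c2)c1 | intermediate
14 | 1,17-bis(4-benzyloxy-3-methoxyphenyl)heptadecane-3,5,7,9,11,13,15-heptone (present as polyenolate) | O=C(CCc1ccc(OCc2ccccc2)c(OC)c1)CC(=O)CC(=O)CC(=O)CC(=O)CC(=O)CC(=O)CCc1ccc(OCc2ccccc2)c(OC)c1 | intermediate (not isolated)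
15 | 9-(4-benzyloxy-3-methoxyphenyl)-1-{2,4-dihydroxy-6-[2-(4-benzyloxy-3-methoxyphenyl)ethyl]phenyl}nonane-1,3,5,7-tetrone | O=C(CC(=O)CC(=O)CC(=O)CCc1ccc(OCc2ccccc2)c(OC)c1)c1c(O)cc(O)cc1CCc1ccc(OCc2ccccc2)c(OC)c1 | intermediate (not isolated)
16 | bis{2,4-dihydroxy-6-[2-(4-benzyloxy-3-methoxyphenyl)ethyl]phenyl}methanone | O=C(c1c(O)cc(O)cc1CCc1ccc(OCc2ccccc2)c(OC)c1)c1c(O)cc(O)cc1CCc1ccc(OCc2ccccc2)c(OC)c1 | intermediate
17 | bis{4-benzyloxy-2-hydroxy-6-[2-(4-benzyloxy-3-methoxyphenyl)ethyl]phenyl}methanone | O=C(c1c(O)cc(OCc2ccccc2)cc1CCc1ccc(OCc2ccccc2)c(OC)c1)c1c(O)cc(OCc2ccccc2)cc1CCc1ccc(OCc2ccccc2)c(OC)c1 | intermediate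
18 | bis{4-benzyloxy-2-methoxy-6-[2-(4-benzyloxy-3-methoxyphenyl)ethyl]phenyl}methanone | COc1cc(OCc2ccccc2)cc(CCc2ccc(OCc3ccccc3)c(OC)c2)c1C(=O)c1c(CCc2ccc(OCc3ccccc3)c(OC)c2)cc(OCc2ccccc2)cc1OC | intermediate
19 | bis{4-benzyloxy-2-methoxy-6-[2-(4-benzyloxy-3-methoxyphenyl)ethyl]phenyl}methanol | COc1cc(OCc2ccccc2)cc(CCc2ccc(OCc3ccccc3)c(OC)c2)c1C(O)c1c(CCc2ccc(OCc3ccccc3)c(OC)c2)cc(OCc2ccccc2)cc1OC | intermediate
20 | bis{4-hydroxy-2-methoxy-6-[2-(4-hydroxy-3-methoxyphenyl)ethyl]phenyl}methane (CNP0079383.0) | COc1cc(CCc2cc(O)cc(OC)c2Cc2c(CCc3ccc(O)c(OC)c3)cc(O)cc2OC)ccc1O | target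

## Step count and least certain steps

Total step count: 12. Longest linear sequence: 12 steps (1 to 20); 3 and 9 are commercial and enter in steps 2 and 5.

Step 8 (key step). The most likely failure is folding in the wrong register: the open-chain polyenolate may close C6 onto C7 or C4 onto C3', or simply re-close to a pyranone, because every carbonyl in 14 belongs to a beta-dicarbonyl array and the preference for C1 as electrophile is a matter of degree. Hydroxide-induced retro-Claisen chain scission and air oxidation of the polyphenolate are secondary risks. The fallback uses known chemistry, sets out from 2 and returns at 16: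
- 2 is converted with N-hydroxyphthalimide and a carbodiimide into the redox-active ester 1,3-dioxoisoindolin-2-yl 3-(4-benzyloxy-3-methoxyphenyl)propanoate F1.
- Nickel-catalysed decarboxylative cross-coupling (NiCl2(dme), 4,4'-di-tert-butyl-2,2'-bipyridine) of F1 with [3,5-bis(methoxymethoxy)phenyl]zinc chloride F2, prepared from the corresponding aryl bromide, gives the bibenzyl 1-benzyloxy-4-{2-[3,5-bis(methoxymethoxy)phenyl]ethyl}-2-methoxybenzene F3.
- N-Bromosuccinimide brominates the resorcinol ring between the arm and one acetal oxygen to give 1-benzyloxy-4-{2-[2-bromo-3,5-bis(methoxymethoxy)phenyl]ethyl}-2-methoxybenzene F4.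
- Bromine–lithium exchange (n-BuLi, −78 °C) and addition of half an equivalent of ethyl formate give the symmetric carbinol bis{2-[2-(4-benzyloxy-3-methoxyphenyl)ethyl]-4,6-bis(methoxymethoxy)phenyl}methanol F5.
- Dess–Martin oxidation gives bis{2-[2-(4-benzyloxy-3-methoxyphenyl)ethyl]-4,6-bis(methoxymethoxy)phenyl}methanone F6, and HCl in methanol removes the four acetal groups to give 16.

Step 5. Proton transfer from the enolisable aldehyde to the lateral anion (followed by opening of the dioxolane), or incomplete second lithiation in the presence of the aldolate, would leave mono-adduct and recovered 9. The fallback forms the same bonds at the ketone oxidation level; it sets out from 7 and returns at 12, bypassing 8, 11 and step 6. 7 is converted with N,O-dimethylhydroxylamine hydrochloride and i-PrMgCl into 2-{2-[2-(4-benzyloxy-3-methoxyphenyl)ethyl]-1,3-dioxolan-2-yl}-N-methoxy-N-methylacetamide F7. Then 9 is lithiated and treated with F7 twice in succession; the chelated tetrahedral adducts persist until the acidic quench, so no acidic diketone is present in the flask to consume base or to offer a second deprotonation site.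

Step 9. Loss of site selectivity is the concern: in the twisted, tetra-ortho-substituted ketone the ortho hydroxyls may be less firmly hydrogen-bonded than in a planar aryl ketone, so over-benzylation can compete. The fallback reverses the logic; it sets out from 16 and returns at 17. All four phenols are benzylated (excess BnBr, K2CO3, DMF) to bis{2,4-bis(benzyloxy)-6-[2-(4-benzyloxy-3-methoxyphenyl)ethyl]phenyl}methanone F8, and the two benzyl ethers ortho to the carbonyl are then removed by chelation-controlled cleavage with MgBr2·OEt2.

Step 12. Hydrogenolysis of the carbinol C–O bond may stall, because a carbon between four ortho substituents cannot lie flat on the catalyst, while the benzyl ethers are lost; the electron-rich benzhydryl cation may also fragment under the acidic conditions. The fallback separates the two tasks; it sets out from 19 and returns at 20. Ionic hydrogenation (Et3SiH, CF3CO2H, CH2Cl2, 0 °C), which needs no surface contact, gives bis{4-benzyloxy-2-methoxy-6-[2-(4-benzyloxy-3-methoxyphenyl)ethyl]phenyl}methane F9, and plain hydrogenolysis over Pd/C then removes the four benzyl groups.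

## Further compounds

F1 | step 8 | 1,3-dioxoisoindolin-2-yl 3-(4-benzyloxy-3-methoxyphenyl)propanoate | COc1cc(CCC(=O)ON2C(=O)c3ccccc3C2=O)ccc1OCc1ccccc1
F2 | step 8 | [3,5-bis(methoxymethoxy)phenyl]zinc chloride | COCOc1cc(OCOC)cc([Zn]Cl)c1
F3 | step 8 | 1-benzyloxy-4-{2-[3,5-bis(methoxymethoxy)phenyl]ethyl}-2-methoxybenzene | COCOc1cc(OCOC)cc(CCc2ccc(OCc3ccccc3)c(OC)c2)c1
F4 | step 8 | 1-benzyloxy-4-{2-[2-bromo-3,5-bis(methoxymethoxy)phenyl]ethyl}-2-methoxybenzene | COCOc1cc(OCOC)c(Br)c(CCc2ccc(OCc3ccccc3)c(OC)c2)c1
F5 | step 8 | bis{2-[2-(4-benzyloxy-3-methoxyphenyl)ethyl]-4,6-bis(methoxymethoxy)phenyl}methanol | OC(c1c(OCOC)cc(OCOC)cc1CCc1ccc(OCc2ccccc2)c(OC)c1)c1c(OCOC)cc(OCOC)cc1CCc1ccc(OCc2ccccc2)c(OC)c1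
F6 | step 8 | bis{2-[2-(4-benzyloxy-3-methoxyphenyl)ethyl]-4,6-bis(methoxymethoxy)phenyl}methanone | O=C(c1c(OCOC)cc(OCOC)cc1CCc1ccc(OCc2ccccc2)c(OC)c1)c1c(OCOC)cc(OCOC)cc1CCc1ccc(OCc2ccccc2)c(OC)c1
F7 | step 5 | 2-{2-[2-(4-benzyloxy-3-methoxyphenyl)ethyl]-1,3-dioxolan-2-yl}-N-methoxy-N-methylacetamide | CON(C)C(=O)CC1(CCc2ccc(OCc3ccccc3)c(OC)c2)OCCO1
F8 | step 9 | bis{2,4-bis(benzyloxy)-6-[2-(4-benzyloxy-3-methoxyphenyl)ethyl]phenyl}methanone | O=C(c1c(OCc2ccccc2)cc(OCc2ccccc2)cc1CCc1ccc(OCc2ccccc2)c(OC)c1)c1c(OCc2ccccc2)cc(OCc2ccccc2)cc1CCc1ccc(OCc2ccccc2)c(OC)c1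
F9 | step 12 | bis{4-benzyloxy-2-methoxy-6-[2-(4-benzyloxy-3-methoxyphenyl)ethyl]phenyl}methane | COc1cc(OCc2ccccc2)cc(CCc2ccc(OCc3ccccc3)c(OC)c2)c1Cc1c(CCc2ccc(OCc3ccccc3)c(OC)c2)cc(OCc2ccccc2)cc1OC
A1 | alternative 1 | bis{2-methoxy-6-[2-(3-methoxy-4-triisopropylsilyloxyphenyl)ethyl]phenyl}methane | COc1cccc(CCc2ccc(O[Si](C(C)C)(C(C)C)C(C)C)c(OC)c2)c1Cc1c(CCc2ccc(O[Si](C(C)C)(C(C)C)C(C)C)c(OC)c2)cccc1OC
A2 | alternative 1 | bis{4-hydroxy-2-methoxy-6-[2-(3-methoxy-4-triisopropylsilyloxyphenyl)ethyl]phenyl}methane | COc1cc(O)cc(CCc2ccc(O[Si](C(C)C)(C(C)C)C(C)C)c(OC)c2)c1Cc1c(CCc2ccc(O[Si](C(C)C)(C(C)C)C(C)C)c(OC)c2)cc(O)cc1OC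
A3 | alternative 2 | 2,2',4,4'-tetrahydroxybenzophenone | O=C(c1ccc(O)cc1O)c1ccc(O)cc1O
A4 | alternative 2 | bis(4-benzyloxy-2-methoxyphenyl)methanone | COc1cc(OCc2ccccc2)ccc1C(=O)c1ccc(OCc2ccccc2)cc1OC
A5 | alternative 2 | 1-benzyloxy-4-ethenyl-2-methoxybenzene | C=Cc1ccc(OCc2ccccc2)c(OC)c1
A6 | alternative 2 | bis{4-benzyloxy-2-methoxy-6-[2-(4-benzyloxy-3-methoxyphenyl)ethyl]phenyl}methanone | COc1cc(OCc2ccccc2)cc(CCc2ccc(OCc3ccccc3)c(OC)c2)c1C(=O)c1c(CCc2ccc(OCc3ccccc3)c(OC)c2)cc(OCc2ccccc2)cc1OC
A7 | alternative 3 | 1-fluoro-3-methoxy-5-(triisopropylsilyloxy)benzene | COc1cc(F)cc(O[Si](C(C)C)(C(C)C)C(C)C)c1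
A8 | alternative 3 | [2-(4-benzyloxy-3-methoxyphenyl)ethyl]magnesium bromide | COc1cc(CC[Mg]Br)ccc1OCc1ccccc1
A9 | alternative 3 | 3-methoxy-5-(triisopropylsilyloxy)benzyne | COC1=CC(O[Si](C(C)C)(C(C)C)C(C)C)=CC#C1
A10 | alternative 3 | 2-[2-(4-benzyloxy-3-methoxyphenyl)ethyl]-6-methoxy-4-(triisopropylsilyloxy)benzaldehyde | COc1cc(O[Si](C(C)C)(C(C)C)C(C)C)cc(CCc2ccc(OCc3ccccc3)c(OC)c2)c1C=O
A11 | alternative 3 | bis{2-[2-(4-benzyloxy-3-methoxyphenyl)ethyl]-6-methoxy-4-(triisopropylsilyloxy)phenyl}methanol | OC(c1c(CCc2ccc(OCc3ccccc3)c(OC)c2)cc(O[Si](C(C)C)(C(C)C)C(C)C)cc1OC)c1c(CCc2ccc(OCc3ccccc3)c(OC)c2)cc(O[Si](C(C)C)(C(C)C)C(C)C)cc1OC
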